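**Retrosynthetic overview**
- 12 ⇐ methyl ketone 10: the side-chain carbinol is made last by asymmetric Corey–Chaykovsky epoxidation and sulfonium-ylide opening. 10 ⇐ terminal alkene 9 by Wacker oxidation.
- 9 ⇐ bromocyclohexanone 8 by equatorial methyl addition to the ring ketone.
- 8 ⇐ lactol 6 by a bromonium-relay O→C carbocyclization. This forms the only carbocycle and its C–C bond.
- 6 ⇐ bromolactone 4 + 4-pentenyl Grignard 5. 4 ⇐ geranylacetic acid 3 by organocatalytic asymmetric 6-endo bromolactonization, which sets the first two stereocentres.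
- 3 ⇐ geranyl bromide 1 + acetic acid 2. Ring order: temporary δ-lactone/oxane first, then the cyclohexane.

Assumption: the configuration is taken exactly as in the SMILES, i.e. (1R,2S,3S,4S) in the ring and (3S) in the side chain; 1 and 5 (as a THF solution) are bought.

**Step 1**
Reactants: 1 geranyl bromide, (2E)-1-bromo-3,7-dimethylocta-2,6-diene; 2 acetic acid
Product: 3 (4E)-5,9-dimethyldeca-4,8-dienoic acid (geranylacetic acid)
Conditions: LDA (2.2 equiv), THF/HMPA, 0 → 35 °C; then 1, 0 °C → rt; 1 M HCl
Reagents that add atoms: none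
Why: Alkylation of the acetic acid dianion (carboxylic acid enediolate alkylation) with the primary allylic bromide goes SN2 at C1 and keeps the E-alkene; no stereocentre is formed.

**Step 2**
Reactants: 3 (4E)-5,9-dimethyldeca-4,8-dienoic acid
Product: 4 (5S,6R)-5-bromo-6-methyl-6-(4-methylpent-3-en-1-yl)oxan-2-one
Conditions: quinine- or quinidine-derived amino-thiocarbamate catalyst (10 mol %, pseudo-enantiomer giving (5S,6R)-4), NBS (1.1 equiv), NsNH2 (0.5 equiv), CHCl3/PhMe 1:2, −78 °C, dark
Reagents that add atoms: N-bromosuccinimide, O=C1CCC(=O)N1Br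
Why: Organocatalytic asymmetric bromolactonization: the bifunctional catalyst binds the acid and NBS, so Br+ reaches only the proximal alkene, the carboxylate opens the bromonium anti at the tertiary carbon (6-endo), and the catalyst's face selection sets C5 (S) and C6 (R).

**Step 3**
Reactants: 4 (5S,6R)-5-bromo-6-methyl-6-(4-methylpent-3-en-1-yl)oxan-2-one; 5 pent-4-en-1-ylmagnesium bromide
Product: 6 (5S,6R)-5-bromo-6-methyl-6-(4-methylpent-3-en-1-yl)-2-(pent-4-en-1-yl)oxan-2-ol (lactol, C2 epimers, in equilibrium with the open-chain δ-hydroxy ketone)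
Conditions: 5 (1.15 equiv), THF, −78 °C; cold quench into pH 7 buffer
Reagents that add atoms: none
Why: Mono-addition of a Grignard reagent to a δ-lactone at −78 °C stops at the magnesium lactolate because the tertiary alkoxide is a poor leaving group, the cold buffered quench avoids enolisation and epoxide closure, and the two stereocentres are untouched.

**Step 4**
Reactants: 6 (5S,6R)-5-bromo-6-methyl-6-(4-methylpent-3-en-1-yl)-2-(pent-4-en-1-yl)oxan-2-ol
Product: 8 (2S,3S,4S)-4-bromo-2-(but-3-en-1-yl)-3-methyl-3-(4-methylpent-3-en-1-yl)cyclohexan-1-one, via (Z)-exocyclic enol ether 7 (not isolated)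
Conditions: TMSOTf (2.3 equiv), 2,6-di-tert-butyl-4-methylpyridine (2.5 equiv), CH2Cl2 (0.01 M), −78 → −30 °C; aq NaHCO3
Reagents that add atoms: none
Why: Proposed new method: a bromonium-relay Ferrier-type 1,3 O→C carbocyclization in which silyl-assisted dehydration gives enol ether 7, O-silylation then heterolyses its tertiary C6–O1 bond with anchimeric help from the anti-periplanar equatorial bromine, and the resulting configurationally defined bromonium ion is captured by the tethered (Z)-silyl enol ether through a chair transition state anti to bromine (net retention at the quaternary carbon by double inversion, new C2 centre equatorial from the Z-enol geometry, high dilution to suppress alkene-to-alkene Br+ transfer); the closest known reactions are the Petasis–Ferrier/Ferrier carbocyclization and enantiospecific polyene cyclizations of bromonium ions generated from enantiopure bromohydrin derivatives.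

**Step 5**
Reactants: 8 (2S,3S,4S)-4-bromo-2-(but-3-en-1-yl)-3-methyl-3-(4-methylpent-3-en-1-yl)cyclohexan-1-one
Product: 9 (1R,2S,3S,4S)-4-bromo-2-(but-3-en-1-yl)-1,3-dimethyl-3-(4-methylpent-3-en-1-yl)cyclohexan-1-ol
Conditions: MeMgBr, anhydrous CeCl3, THF, −78 °C; aq NH4Cl
Reagents that add atoms: methylmagnesium bromide, C[Mg]Br
Why: Organocerium 1,2-addition is non-basic (no C2 epimerisation, no cyclopropane from the γ-bromo ketone), and the axial C3 methyl blocks axial attack, so methyl enters equatorially and gives the axial (1R) alcohol.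

**Step 6**
Reactants: 9 (1R,2S,3S,4S)-4-bromo-2-(but-3-en-1-yl)-1,3-dimethyl-3-(4-methylpent-3-en-1-yl)cyclohexan-1-ol
Product: 10 4-[(1S,2S,3S,6R)-3-bromo-6-hydroxy-2,6-dimethyl-2-(4-methylpent-3-en-1-yl)cyclohexyl]butan-2-one
Conditions: PdCl2 (10 mol %), CuCl (1 equiv), O2 (1 atm), DMF/H2O 7:1, rt
Reagents that add atoms: water, O
Why: Tsuji–Wacker oxidation converts only the monosubstituted terminal alkene into the methyl ketone (Markovnikov), the trisubstituted alkene, the bromide and the tertiary alcohol being inert; no stereocentre changes.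

**Step 7**
Reactants: 10 4-[(1S,2S,3S,6R)-3-bromo-6-hydroxy-2,6-dimethyl-2-(4-methylpent-3-en-1-yl)cyclohexyl]butan-2-one
Product: 11 (1R,2S,3S,4S)-4-bromo-1,3-dimethyl-2-{2-[(2S)-2-methyloxiran-2-yl]ethyl}-3-(4-methylpent-3-en-1-yl)cyclohexan-1-ol
Conditions: Me3S(O)I, NaH, THF; then La–Li3–tris(binaphthoxide) (LLB, 5 mol %), (2,4,6-(MeO)3C6H2)3P=O (5 mol %), 5 Å MS, rt
Reagents that add atoms: trimethylsulfoxonium iodide, C[S+](C)(C)=O.[I-]
Why: Catalytic asymmetric Corey–Chaykovsky epoxidation of a methyl ketone, in which the LLB complex differentiates the ketone faces (methyl versus primary alkyl) independently of the remote ring, the BINOL antipode being chosen to give the (2S)-epoxide.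

**Step 8**
Reactants: 11 (1R,2S,3S,4S)-4-bromo-1,3-dimethyl-2-{2-[(2S)-2-methyloxiran-2-yl]ethyl}-3-(4-methylpent-3-en-1-yl)cyclohexan-1-ol
Product: 12 (1R,2S,3S,4S)-4-bromo-2-[(3S)-3-hydroxy-3-methylpent-4-en-1-yl]-1,3-dimethyl-3-(4-methylpent-3-en-1-yl)cyclohexan-1-ol
Conditions: Me3SI (4 equiv), n-BuLi (3.9 equiv), THF, −10 °C → rt
Reagents that add atoms: trimethylsulfonium iodide, C[S+](C)C.[I-]
Why: Sulfonium-ylide one-carbon homologation of a 2,2-disubstituted epoxide to an allylic alcohol: the ylide opens the epoxide at CH2 and the betaine eliminates Me2S, so the C–O bond at the quaternary carbon is never broken and (S) is retained.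

**Compound list**
1 | geranyl bromide, (2E)-1-bromo-3,7-dimethylocta-2,6-diene | CC(C)=CCC/C(C)=C/CBr | starting material
2 | acetic acid | CC(=O)O | starting material
3 | (4E)-5,9-dimethyldeca-4,8-dienoic acid | OC(=O)CC/C=C(\C)CCC=C(C)C | intermediate
4 | (5S,6R)-5-bromo-6-methyl-6-(4-methylpent-3-en-1-yl)oxan-2-one | O1[C@](C)(CCC=C(C)C)[C@@H](Br)CCC1=O | intermediate
5 | pent-4-en-1-ylmagnesium bromide | C=CCCC[Mg]Br | starting material
6 | (5S,6R)-5-bromo-6-methyl-6-(4-methylpent-3-en-1-yl)-2-(pent-4-en-1-yl)oxan-2-ol (C2 epimers) | O1[C@](C)(CCC=C(C)C)[C@@H](Br)CCC1(O)CCCC=C | intermediate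
7 | (2Z,5S,6R)-5-bromo-6-methyl-6-(4-methylpent-3-en-1-yl)-2-(pent-4-en-1-ylidene)oxane | O1[C@](C)(CCC=C(C)C)[C@@H](Br)CC/C1=C/CCC=C | intermediate
8 | (2S,3S,4S)-4-bromo-2-(but-3-en-1-yl)-3-methyl-3-(4-methylpent-3-en-1-yl)cyclohexan-1-one | C=CCC[C@H]1[C@](C)(CCC=C(C)C)[C@@H](Br)CCC1=O | intermediate
9 | (1R,2S,3S,4S)-4-bromo-2-(but-3-en-1-yl)-1,3-dimethyl-3-(4-methylpent-3-en-1-yl)cyclohexan-1-ol | C=CCC[C@H]1[C@](C)(CCC=C(C)C)[C@@H](Br)CC[C@@]1(C)O | intermediate
10 | 4-[(1S,2S,3S,6R)-3-bromo-6-hydroxy-2,6-dimethyl-2-(4-methylpent-3-en-1-yl)cyclohexyl]butan-2-one | CC(=O)CC[C@H]1[C@](C)(CCC=C(C)C)[C@@H](Br)CC[C@@]1(C)O | intermediate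
11 | (1R,2S,3S,4S)-4-bromo-1,3-dimethyl-2-{2-[(2S)-2-methyloxiran-2-yl]ethyl}-3-(4-methylpent-3-en-1-yl)cyclohexan-1-ol | C1[C@@](C)(O1)CC[C@H]2[C@](C)(CCC=C(C)C)[C@@H](Br)CC[C@@]2(C)O | intermediate
12 | (1R,2S,3S,4S)-4-bromo-2-[(3S)-3-hydroxy-3-methylpent-4-en-1-yl]-1,3-dimethyl-3-(4-methylpent-3-en-1-yl)cyclohexan-1-ol | C=C[C@@](C)(O)CC[C@H]1[C@](C)(CCC=C(C)C)[C@@H](Br)CC[C@@]1(C)O | target

**Step count**
Total steps: 8. Longest linear sequence: 8 (from 1 and 2 to 12).

**Three steps most likely to fail**

Step 4 (the proposed new step). Risks are E1 loss from the bromonium ion, Br+ transfer to the other alkenes with loss of enantiopurity, and poor control of the enol geometry and hence of the C2 centre. The fallback uses known reaction types, sets out from 6 and comes back at 8. The open-chain tautomer of 6 is trapped with TMSOTf and excess Et3N (−78 → 0 °C, soft-enolisation silylation) as the bis-silyl compound (5Z,9S,10R)-9-bromo-10,14-dimethyl-6,10-bis(trimethylsilyloxy)pentadeca-1,5,13-triene F1; the unproductive regio- and geometric isomers are separated and recycled. F1 is then treated with Me2AlCl in CH2Cl2 at −78 °C. The Lewis acid ionises the tertiary silyl ether of the bromohydrin derivative to the same bromonium ion (the documented way to make enantiopure bromonium ions for polyene cyclization), and the preformed silyl enol ether alkylates it in a Mukaiyama-type SN1 step to give 8.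

Step 2. The distal trisubstituted alkene may compete for Br+ or shuttle it, and the enantioselectivity on this dialkyl-substituted alkene is untested. The fallback sets out from 3 and comes back at 4. Uncatalysed bromolactonization (NBS, NaHCO3, CH2Cl2, 0 °C) gives the racemic trans-lactone, that is 4 together with its enantiomer (5R,6S)-5-bromo-6-methyl-6-(4-methylpent-3-en-1-yl)oxan-2-one F2. F2 is removed by preparative chiral SFC, so the stereocontrol comes from resolution instead of catalysis at the cost of half the material.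

Step 7. The catalyst must override nothing but also gets no help from the remote ring, the substrate is a dialkyl methyl ketone carrying a free tertiary alcohol, and the selectivity may be modest. The fallback sets out from 10 and comes back at 12 directly, bypassing 11. Vinylmagnesium bromide with CeCl3 (THF, −78 °C) adds to the methyl ketone without facial control and gives 12 together with its C3 epimer (1R,2S,3S,4S)-4-bromo-2-[(3R)-3-hydroxy-3-methylpent-4-en-1-yl]-1,3-dimethyl-3-(4-methylpent-3-en-1-yl)cyclohexan-1-ol F3 in about 1:1 ratio. The two are separated by preparative HPLC.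

**Further compounds**
F1 | step 4 | (5Z,9S,10R)-9-bromo-10,14-dimethyl-6,10-bis(trimethylsilyloxy)pentadeca-1,5,13-triene | C[Si](C)(C)O[C@](C)(CCC=C(C)C)[C@@H](Br)CC/C(O[Si](C)(C)C)=C/CCC=C
F2 | step 2 | (5R,6S)-5-bromo-6-methyl-6-(4-methylpent-3-en-1-yl)oxan-2-one | O1[C@@](C)(CCC=C(C)C)[C@H](Br)CCC1=O
F3 | step 7 | (1R,2S,3S,4S)-4-bromo-2-[(3R)-3-hydroxy-3-methylpent-4-en-1-yl]-1,3-dimethyl-3-(4-methylpent-3-en-1-yl)cyclohexan-1-ol | C=C[C@](C)(O)CC[C@H]1[C@](C)(CCC=C(C)C)[C@@H](Br)CC[C@@]1(C)O
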